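## Retrosynthetic overview

1. The side-chain oxirane is the last ring made: reagent-controlled epoxidation of the C10=C11 alkene of a diene bis-angelate, which comes from double angeloylation of a chlorohydrin triol.
2. The triol side chain comes from an α-methylene aldehyde by asymmetric allylboration (sets C8) and allyl-to-prenyl cross-metathesis; these are the only C–C bonds made.
3. Key step: the ring C4–O and C3–Cl bonds come from one hydroxyl-directed titanium chlorohydroxylation of an all-cis cyclohexenol, through a ring epoxide that is opened in the same flask.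
4. That cyclohexenol comes from (S)-carvone by α′-hydroxylation, Mitsunobu acetoxylation with inversion (C6–OAc cis to the side chain), ene chlorination of the isopropenyl methyl and Luche reduction.
5. Ring order: the cyclohexane is bought with carvone; the C3/C4 oxirane is formed and opened in step 5; the C10/C11 oxirane is closed in step 10.

Assumption: (−)-Ipc2B(allyl) and the L-configured Shi ketone are bought; locants follow the target: ring C1 (bears the side chain), C2 (CH2), C3 (Cl), C4 (C(OH)CH3), C5 (O-angeloyl), C6 (OAc); chain C7(=C14H2), C8 (O-angeloyl), C9, C10/C11 (oxirane).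

## Route

Step 1
Reactants: 1 (S)-(+)-carvone
Product: 3 (5R,6R)-6-hydroxy-2-methyl-5-(prop-1-en-2-yl)cyclohex-2-en-1-one (trans-6-hydroxycarvone), via potassium α′-dienolate 2 (not isolated)
Conditions: KN(SiMe3)2, THF, −78 °C; then 2-(phenylsulfonyl)-3-phenyloxaziridine, −78 °C; aq. NH4Cl
Reagents that add atoms: 2-(phenylsulfonyl)-3-phenyloxaziridine, O=S(=O)(c1ccccc1)N1OC1c1ccccc1
Why: Kinetic α′-deprotonation gives the cross-conjugated dienolate 2, and electrophilic oxygen transfer from the N-sulfonyloxaziridine (Davis enolate hydroxylation) occurs on the face anti to the neighbouring isopropenyl group, which sets C6 trans to it (6R).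

Step 2
Reactants: 3 trans-6-hydroxycarvone
Product: 4 (5R,6S)-6-acetoxy-2-methyl-5-(prop-1-en-2-yl)cyclohex-2-en-1-one (cis-6-acetoxycarvone)
Conditions: PPh3, DIAD, AcOH, toluene, 0 → 23 °C
Reagents that add atoms: acetic acid, CC(=O)O
Why: Mitsunobu reaction: acetate displaces the α-keto alkoxyphosphonium by SN2 with inversion, so the C6 acetate ends cis to the side chain (6S), and anti elimination is impossible because the only β-hydrogen (C1–H) is cis to the leaving group.

Step 3
Reactants: 4 cis-6-acetoxycarvone
Product: 5 (5R,6S)-6-acetoxy-5-(3-chloroprop-1-en-2-yl)-2-methylcyclohex-2-en-1-one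
Conditions: Ca(OCl)2, solid CO2, CH2Cl2/H2O, 0 °C
Reagents that add atoms: calcium hypochlorite Ca(OCl)2, [Ca+2].[O-]Cl.[O-]Cl
Why: Ene-type allylic chlorination by HOCl made in the flask: the electron-rich 1,1-disubstituted alkene takes up Cl+ at its CH2 terminus and loses a methyl proton while the electron-poor enone alkene is untouched (the reaction known for carvone itself), and no stereocentre is affected.

Step 4
Reactants: 5 allylic chloride
Product: 6 (1S,2R,6R)-6-(3-chloroprop-1-en-2-yl)-2-hydroxy-3-methylcyclohex-3-en-1-yl acetate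
Conditions: NaBH4, CeCl3·7H2O, MeOH, −78 °C
Reagents that add atoms: none
Why: Luche reduction: the hard borohydride attacks the ketone 1,2 and axially, on the face anti to the pseudo-axial C6 acetate, giving the equatorial C5 alcohol cis to the acetate and the side chain, while allylic chloride and ester survive at −78 °C.

Step 5
Reactants: 6 all-cis cyclohexenol
Product: 8 (1S,2S,3S,4S,6R)-4-chloro-6-(3-chloroprop-1-en-2-yl)-2,3-dihydroxy-3-methylcyclohexyl acetate, via titanium-bound syn-epoxy alcohol 7 (not isolated)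
Conditions: TiCl(OiPr)3 (2.0 equiv), t-BuOOH (decane, 1.5 equiv), CH2Cl2, −20 → 0 °C; aq. tartaric acid
Reagents that add atoms: tert-butyl hydroperoxide, CC(C)(C)OO; chlorotitanium triisopropoxide TiCl(OiPr)3, CC(C)O[Ti](Cl)(OC(C)C)OC(C)C
Why: Proposed new method: the C5 hydroxyl exchanges onto tetravalent titanium, the titanium-bound tert-butylperoxide delivers oxygen to the alkene face syn to that C–O–Ti bond to give the bound 2,3-epoxy alkoxide 7, and chloride from a second Lewis-acidic titanium centre opens the activated epoxide anti at the distal secondary carbon C3 (trans-diaxial, and away from tertiary C4 whose cationic character is disfavoured by the C5 oxygen), so the C4–O bond (OH cis to C5–OH) and the C3–Cl bond (trans) are set in one flask; closest known reaction type: titanium alkoxide/t-BuOOH hydroxyl-directed epoxidation combined with the chlorotitanium–tartrate chlorohydroxylation of primary allylic alcohols and titanium-mediated C3-selective opening of 2,3-epoxy alcohols, here proposed ligand-free and substrate-directed on a cyclic secondary allylic alcohol, where it has not been shown.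

Step 6
Reactants: 8 chlorohydrin diol
Product: 9 (1S,2S,3S,4S,6R)-4-chloro-2,3-dihydroxy-3-methyl-6-(3-oxoprop-1-en-2-yl)cyclohexyl acetate
Conditions: NaI (0.2 equiv), NMO (4 equiv), MeCN, 40 °C
Reagents that add atoms: N-methylmorpholine N-oxide, C[N+]1([O-])CCOCC1
Why: Kornblum-type N-oxide oxidation: iodide-catalysed SN2 of the primary allylic halide by the N-oxide oxygen (SN2 and SN2′ give the same product here) and loss of N-methylmorpholine from the alkoxyammonium salt give the α-methylene aldehyde, while the hindered secondary ring chloride, the acetate and the chlorohydrin are inert to the weakly basic N-oxide.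

Step 7
Reactants: 9 α-methylene aldehyde
Product: 11 (1S,2S,3S,4S,6R)-4-chloro-2,3-dihydroxy-6-[(3S)-3-hydroxyhexa-1,5-dien-2-yl]-3-methylcyclohexyl acetate, via bis(isopinocampheyl)borinate 10 (not isolated)
Conditions: (−)-Ipc2B(allyl) (3.5 equiv), Et2O, −78 °C; then HOCH2CH2NH2, 23 °C
Reagents that add atoms: (−)-B-allyldiisopinocampheylborane (from (+)-α-pinene), C=CCB([C@@H]1C[C@@H]2C[C@H]([C@H]1C)C2(C)C)[C@@H]1C[C@@H]2C[C@H]([C@H]1C)C2(C)C
Why: Brown asymmetric allylboration through a chair Zimmerman–Traxler transition state: the (−)-reagent, which turns benzaldehyde into the S carbinol, adds to the same aldehyde face here and sets C8 as S under reagent control, the excess covers the free hydroxyls, and the non-oxidative aminoethanol release spares acetate and chlorohydrin.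

Step 8
Reactants: 11 homoallylic triol
Product: 12 (1S,2S,3S,4S,6R)-4-chloro-2,3-dihydroxy-6-[(3S)-3-hydroxy-6-methylhepta-1,5-dien-2-yl]-3-methylcyclohexyl acetate
Conditions: 2-methyl-2-butene/CH2Cl2 (1:1), RuCl2(=CHPh)(PCy3)(H2IMes) (second-generation Grubbs catalyst, 5 mol %), 40 °C
Reagents that add atoms: 2-methyl-2-butene, CC=C(C)C
Why: Olefin cross-metathesis with excess 2-methyl-2-butene converts the monosubstituted alkene into the prenyl unit, while the 1,1-disubstituted C7=C14 alkene is too hindered to react and ring closure onto it would need a cyclobutene.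

Step 9
Reactants: 12 prenyl triol
Product: 13 (3S)-2-[(1R,2S,3S,4S,5S)-2-acetoxy-3-(angeloyloxy)-5-chloro-4-hydroxy-4-methylcyclohexyl]-6-methylhepta-1,5-dien-3-yl angelate
Conditions: angelic acid, 2,4,6-trichlorobenzoyl chloride, Et3N, toluene, 23 °C; then 12, 75 °C
Reagents that add atoms: angelic acid, C/C=C(/C)C(=O)O
Why: Yamaguchi-type mixed-anhydride esterification run without DMAP keeps the Z geometry of the angeloyl group and acylates the two secondary hydroxyls (C8 and C5), while the tertiary C4 hydroxyl is too hindered to react.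

Step 10
Reactants: 13 diene bis-angelate
Product: 14 target, (2S)-1-[(2S)-3,3-dimethyloxiran-2-yl]-3-[(1R,2S,3S,4S,5S)-2-acetoxy-3-(angeloyloxy)-5-chloro-4-hydroxy-4-methylcyclohexyl]but-3-en-2-yl angelate
Conditions: 1,2:4,5-di-O-isopropylidene-β-L-erythro-2,3-hexodiulo-2,6-pyranose (L-configured Shi ketone, 0.5 equiv), KHSO5 (as 2KHSO5·KHSO4·K2SO4), NaHCO3 (pH ≈ 8), Bu4NHSO4, MeCN/CH2(OMe)2–aq. Na2H2(edta), 0 °C
Reagents that add atoms: potassium peroxymonosulfate KHSO5, [K+].[O-]S(=O)(=O)OO
Why: Shi asymmetric epoxidation: the chiral dioxirane made from the ketone and KHSO5 attacks only the electron-rich trisubstituted C10=C11 alkene through a spiro transition state, the L-configured ketone giving the 10S oxirane (the D-fructose ketone gives 10R), and the pH 8 buffer avoids closing the base-sensitive chlorohydrin.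

## Compound list

1 | (S)-(+)-carvone, (5S)-2-methyl-5-(prop-1-en-2-yl)cyclohex-2-en-1-one | C=C(C)[C@H]1CC=C(C)C(=O)C1 | starting material
2 | potassium (3S)-6-methyl-3-(prop-1-en-2-yl)cyclohexa-1,5-dien-1-olate (α′-dienolate of 1) | C=C(C)[C@H]1CC=C(C)C([O-])=C1.[K+] | intermediate (not isolated)
3 | (5R,6R)-6-hydroxy-2-methyl-5-(prop-1-en-2-yl)cyclohex-2-en-1-one (OH trans to isopropenyl) | C=C(C)[C@H]1CC=C(C)C(=O)[C@@H]1O | intermediate
4 | (5R,6S)-6-acetoxy-2-methyl-5-(prop-1-en-2-yl)cyclohex-2-en-1-one (OAc cis to isopropenyl) | C=C(C)[C@H]1CC=C(C)C(=O)[C@H]1OC(C)=O | intermediate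
5 | (5R,6S)-6-acetoxy-5-(3-chloroprop-1-en-2-yl)-2-methylcyclohex-2-en-1-one | C=C(CCl)[C@H]1CC=C(C)C(=O)[C@H]1OC(C)=O | intermediate
6 | (1S,2R,6R)-6-(3-chloroprop-1-en-2-yl)-2-hydroxy-3-methylcyclohex-3-en-1-yl acetate (OH, OAc and side chain all cis) | C=C(CCl)[C@H]1CC=C(C)[C@@H](O)[C@H]1OC(C)=O | intermediate
7 | (1S,2S,3S,4R,6R)-4-(3-chloroprop-1-en-2-yl)-2-hydroxy-1-methyl-7-oxabicyclo[4.1.0]heptan-3-yl acetate (epoxide oxygen cis to OH; bound to titanium in the flask) | C=C(CCl)[C@H]1C[C@H]2O[C@@]2(C)[C@@H](O)[C@H]1OC(C)=O | intermediate (not isolated)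
8 | (1S,2S,3S,4S,6R)-4-chloro-6-(3-chloroprop-1-en-2-yl)-2,3-dihydroxy-3-methylcyclohexyl acetate | C=C(CCl)[C@H]1C[C@H](Cl)[C@@](C)(O)[C@@H](O)[C@H]1OC(C)=O | intermediate
9 | (1S,2S,3S,4S,6R)-4-chloro-2,3-dihydroxy-3-methyl-6-(3-oxoprop-1-en-2-yl)cyclohexyl acetate | C=C(C=O)[C@H]1C[C@H](Cl)[C@@](C)(O)[C@@H](O)[C@H]1OC(C)=O | intermediate
10 | O-bis(isopinocampheyl)boryl derivative of 11 at the new C8 carbinol (borinate ester) | C=C([C@H](CC=C)OB([C@@H]2C[C@@H]3C[C@H]([C@H]2C)C3(C)C)[C@@H]2C[C@@H]3C[C@H]([C@H]2C)C3(C)C)[C@H]1C[C@H](Cl)[C@@](C)(O)[C@@H](O)[C@H]1OC(C)=O | intermediate (not isolated)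
11 | (1S,2S,3S,4S,6R)-4-chloro-2,3-dihydroxy-6-[(3S)-3-hydroxyhexa-1,5-dien-2-yl]-3-methylcyclohexyl acetate | C=C([C@H](CC=C)O)[C@H]1C[C@H](Cl)[C@@](C)(O)[C@@H](O)[C@H]1OC(C)=O | intermediate
12 | (1S,2S,3S,4S,6R)-4-chloro-2,3-dihydroxy-6-[(3S)-3-hydroxy-6-methylhepta-1,5-dien-2-yl]-3-methylcyclohexyl acetate | C=C([C@H](CC=C(C)C)O)[C@H]1C[C@H](Cl)[C@@](C)(O)[C@@H](O)[C@H]1OC(C)=O | intermediate
13 | (3S)-2-[(1R,2S,3S,4S,5S)-2-acetoxy-3-(angeloyloxy)-5-chloro-4-hydroxy-4-methylcyclohexyl]-6-methylhepta-1,5-dien-3-yl angelate | C=C([C@H](CC=C(C)C)OC(=O)/C(C)=C\C)[C@H]1C[C@H](Cl)[C@@](C)(O)[C@@H](OC(=O)/C(C)=C\C)[C@H]1OC(C)=O | intermediate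
14 | (2S)-1-[(2S)-3,3-dimethyloxiran-2-yl]-3-[(1R,2S,3S,4S,5S)-2-acetoxy-3-(angeloyloxy)-5-chloro-4-hydroxy-4-methylcyclohexyl]but-3-en-2-yl angelate (CNP0313121.1) | C=C([C@H](C[C@@H]1OC1(C)C)OC(=O)/C(C)=C\C)[C@H]1C[C@H](Cl)[C@@](C)(O)[C@@H](OC(=O)/C(C)=C\C)[C@H]1OC(C)=O | target

## Step count and risks

Total step count: 10. Longest linear sequence: 10 steps (one linear chain from (S)-carvone, no protecting groups).

The three steps most likely to fail:

Step 5 (the proposed new method). The titanium/peroxide epoxidation of a secondary cyclohexenol may be slow, the titanium alkoxide may move the neighbouring cis acetate, or chloride may open the epoxide at the wrong carbon. The fallback uses known chemistry and sets out from 6. VO(acac)2 (2 mol %) with t-BuOOH in CH2Cl2 at 0 → 23 °C epoxidises the ring alkene syn to the hydroxyl, and the epoxy alcohol 7 is isolated this time. Ti(OiPr)4 (1.5 equiv) with Et2NH2Cl in CH2Cl2 at 23 °C then opens 7 at the distal carbon C3, and the route is rejoined at 8. This fallback makes no compound outside the compound list (F0).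

Step 2. The Mitsunobu displacement at the flanked α-ketol carbon may be slow, may give retention through an acyloxyphosphonium pathway, or may epimerise C6. The fallback replaces SN2 inversion by face-selective protonation and sets out from 3. Ac2O/pyridine gives trans-6-acetoxycarvone F1. TMSOTf/Et3N in CH2Cl2 (−78 → 0 °C) then gives the cross-conjugated silyl dienol ether F2, in which C6 is planar (C6–H is the only α-hydrogen of the ketone). Bu4NF/AcOH in THF at −78 °C releases the enolate and protonates C6 from the face anti to the isopropenyl group (kinetic protonation), which puts the acetate cis and comes back to the route at 4.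

Step 9. The C5 hydroxyl sits between a fully substituted carbinol carbon and the axial acetate, so acylation may be slow. In that case base-promoted acetyl migration from C6 to C5, or angelate-to-tiglate isomerisation at 75 °C, can compete. The fallback builds the angelate double bonds instead of transferring them and sets out from 12. DIC/DMAP esterification of both secondary hydroxyls with 2-[bis(2,2,2-trifluoroethoxy)phosphoryl]propanoic acid in CH2Cl2 at 23 °C gives the bis(phosphonopropionate) F3. Still–Gennari olefination (KN(SiMe3)2 2.0 equiv, 18-crown-6, THF, −78 °C, then CH3CHO) then forms both Z-trisubstituted alkenes; the phosphonate C–H is far more acidic than the tertiary hydroxyl, so the chlorohydrin is not deprotonated. The route is rejoined at 13.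

## Further compounds

F0 | step 5 | none | none
F1 | step 2 | (5R,6R)-6-acetoxy-2-methyl-5-(prop-1-en-2-yl)cyclohex-2-en-1-one (trans-6-acetoxycarvone) | C=C(C)[C@H]1CC=C(C)C(=O)[C@@H]1OC(C)=O
F2 | step 2 | (6R)-3-methyl-6-(prop-1-en-2-yl)-2-[(trimethylsilyl)oxy]cyclohexa-1,3-dien-1-yl acetate | C=C(C)[C@H]1CC=C(C)C(O[Si](C)(C)C)=C1OC(C)=O
F3 | step 9 | bis{2-[bis(2,2,2-trifluoroethoxy)phosphoryl]propanoate} of 12 at the C5 and C8 hydroxyls (epimer mixture at the two phosphonate-bearing carbons) | C=C([C@H](CC=C(C)C)OC(=O)C(C)P(=O)(OCC(F)(F)F)OCC(F)(F)F)[C@H]1C[C@H](Cl)[C@@](C)(O)[C@@H](OC(=O)C(C)P(=O)(OCC(F)(F)F)OCC(F)(F)F)[C@H]1OC(C)=O
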